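Count the free base.

| setting | Thursday's | Wednesday's | noon | dusk | summer |
|---|---|---|---|---|---|
| electrophile | 1 mM | 1 mM | 1.0 mM | 1.0 mM | 1.0 mM |
| free base | 0.43 mM | 1.9 mM | 0.300 mM | 0.600 mM | 1.20 mM |
| protonated nucleophile | 1.2 mM | 1.2 mM | 1.20 mM | 1.20 mM | 1.20 mM |
| remark | run made earlier | run made earlier |  |  |  |
| time |  |  | 25 min | 25 min | 25 min |

| run | time / min | electrophile / % | target / % |
|---|---|---|---|
| Thursday's | 2.00 | 78.3 | 21.0 |
| Thursday's | 4.00 | 76.2 | 23.3 |
| Thursday's | 6.00 | 76.5 | 23.2 |
| Thursday's | 8.00 | 76.5 | 22.8 |
| Thursday's | 10.0 | 76.8 | 23.7 |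
| Thursday's | 12.0 | 76.8 | 23.3 |
| Wednesday's | 1.00 | 66.7 | 33.1 |
| Wednesday's | 1.50 | 55.5 | 44.2 |
| Wednesday's | 3.00 | 36.8 | 64.1 |
| Wednesday's | 5.00 | 22.9 | 76.0 |
| Wednesday's | 8.00 | 16.3 | 84.7 |
| Wednesday's | 12.0 | 11.7 | 88.5 |

(each reading ± 0.5 percentage points)



- part of the electrophile that has reacted at the end, noon
- part of the electrophile that has reacted at the end, dusk
- part of the electrophile that has reacted at the end, summer
- what raising the concentration of free base from its lowest to its highest value here does to the part of the electrophile that has reacted (changes below 5 percentage points count as none) (no change / it falls / it rises)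

Thursday's and Wednesday's flasks look nearly the same: each holds 1 mM of electrophile and 1.2 mM of protonated nucleophile, and they part in free base, 0.43 mM against 1.9 mM. Thursday's target reads 23.3% at 4.00 min and 23.3% at 12.0 min, flat within the scatter of 0.5 percentage points, with 76.8% of the electrophile unreacted. Wednesday's target climbs to 88.5% over the same time.

Thursday's plateau gives 1.85 free base per target: this is the base cost, the free base charged over the target made at a stall. Read this way, free base is the limiting reagent on Thursday. At that cost Wednesday's free base pays for 1.03 mM of target, more than Thursday's plateau of 0.233 mM.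

Wednesday's electrophile falls to 66.7% after 1.00 min, which as an exponential decay is a half-life of 1.71 min. The 25 min asked holds 14.6 such half-lives, so each new flask should reach its stall, and its reacted part is its free base over the cost. That reckoning gives 16.3% at noon, 32.5% at dusk and 65.0% in summer.

The forecast, reading “base exhaustion at close to two base per target”, gives 16%, 32% and 63%, and says it rises. In summer it stands below the reckoning here.

The flask gives 17.4% at noon, 31.3% at dusk and 59.7% in summer; from the lowest free base to the highest, the reacted part: it rises, by 42 points.

    nucleophile + acid set free ⇌ protonated nucleophile, settled at all times (K = 4.90 × 10⁶ M⁻¹)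
    acid set free + free base ⇌ salt of the base (K = 5.60 × 10⁶ M⁻¹, k = 830 M⁻¹ s⁻¹)
    electrophile + nucleophile ⇌ acid set free + target (K = 2.90, k = 310 M⁻¹ s⁻¹)

At the end of summer 1.1% of the free base is still free, against 40% of the electrophile, and at 250 min the answer reads 59.7%. Summer's charge over its target comes to 2.01 free base per target, and noon's to 1.72. At the cost of 1.85, the flask like dusk but charged with 0.24 mM of free base comes out at 13.0%, and that flask ends at 14.8%.

The numbers in the tables come from a simulation with made-up constants; noise was put on by code.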